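## Structural features

The target 18 is a cross-conjugated cyclohexa-2,5-dienone (ring A: C1 carbonyl, C2 allyl, C3–H, C4 quaternary, C5 methoxy, C6–H). It is joined through the chain C8 (CHMe)–C7 (CH2) to a 3,4-dimethoxyphenyl ring (ring B), and the two rings share no atom. The only stereocentres, C4 (S; bearing OMe, C3, C5 and C8) and C8 (S), are directly bonded. The C1=O/C6=C5–OMe unit is a vinylogous ester and the C4 ether is a quinol ether, so acid can hydrolyse or transpose the former and ionise or rearrange the latter (dienone–phenol type). The terminal alkene of the allyl group is one bond away from conjugation, and C8 can epimerise whenever it sits α to a carbonyl group. The real difficulty is C4: a fully substituted, oxygen-bearing carbon between two sp2 ring carbons, to be set relative to C8, whose methyl and arylmethyl groups differ too little for useful substrate control. The key step exploits the para relationship of the C4 oxygen and the C1 carbonyl: C4–C5(OMe)=C6–C1(=O), with an oxygen bridging C4 and C1, is a γ-substituted methyl tetronate, and its 2-silyloxyfuran is a diene with termini C4 and C1. The missing atoms C2 and C3, with the allyl group, come from an α-allylacrolein whose formyl group activates the [4+2] step, blocks aromatisation at C2 and is removed afterwards.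

## Logic of the disconnections

18 ⇒ 17. The O–CH3 bond on the C4 oxygen is cut last. In 17 no C–H is enolisable, so a base can only alkylate oxygen. The forward step must methylate a hindered tertiary alkoxide faster than it adds to the dienone.

17 ⇒ 14. The C2=C3 π bond is removed. A [4+2] step leaves C2 and C3 saturated, and in 14 C2 is the only enolisable position, so enolisation is unambiguous. The forward step must take the hydrogen from ring C3 and not from the allylic side-chain methylene.

14 ⇒ 13. A formyl group is added at C2 (C2–CHO bond). It activates the dienophile, and as part of a non-enolisable β-keto aldehyde it can leave by retro-Claisen cleavage. This erases the C2 stereocentre, so only the C4 selectivity of the ring-forming step matters. The forward step needs attack at the formyl carbon rather than at C1.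

13 ⇒ 9 + 11. After the C4 oxygen is reconnected to C1 (intermediate 12), the bonds C3–C4 and C1–C2 are cut. This removes ring A, the C4 stereocentre and the whole oxygen pattern in one operation (C5–OMe against C1=O is fixed by construction) and gives two fragments. The forward step needs regiocontrol (C4 to the CH2 terminus), the exo-formyl mode, and catalyst-controlled facial selectivity against a weak opposing bias from C8.

11 ⇒ 10. The C2=CH2 bond (future C2–C3) is cut to formaldehyde; the forward step is an α-methylenation.

9 ⇒ 8. The Si–O bond is cut, returning to a stable lactone. The lactone γ-centre of 8 becomes sp2 in the forward step and need not be controlled.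

8 ⇒ 5 + 6. The C4–C5 bond and the lactone C–O bond are cut. 6 supplies C5, C6 and C1 with both oxygens at the right oxidation level. The forward addition must be faster than enolisation of 5, the only compound in which C8 is α to a carbonyl.

5 ⇒ 4 ⇒ 3. Oxidation-level change and release of the auxiliary; 4 is the stable storage point before the labile aldehyde.

3 ⇒ 1 + 2. The C7–C8 bond is cut, and auxiliary-controlled enolate alkylation sets C8. This is preferred to hydrogenation of an α-methylcinnamic acid with Ru(OAc)2(binap), whose selectivity depends on the ligand, and it is two steps shorter.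

## Other disconnections considered

Alternative 1: The cut is C4–C8 plus a temporary C6–C7 bond, a retro-[5+2] addition of an arylpropene across C4 and C6 of a quinone-derived cation. Forward, the achiral quinone monoketal A1 would be ionised by a confined chiral Brønsted acid of the imidodiphosphorimidate class. The 4-methoxy cation, ion-paired with the chiral anion, would bond at C4 to the methyl-bearing carbon of the (Z)-propenylarene A2, C6 would capture the benzylic cation, and loss of the methyl group from the C5 oxygen would leave the bridged diketone A3. Reductive scission of the C6–C7 bond of A3 (benzylic and α to two carbonyls, for example with SmI2) and O-methylation at the C5 oxygen would give 18.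
- In its favour: C4 and C8 are formed together, with relative configuration from the (Z)-alkene and the endo approach. The allyl group and C2=C3 are present from the start. Both inputs are achiral, and only about three steps follow.
- Against it here: absolute control rests on ion pairing of a flat delocalised cation, which is not established for this cation class. The cation could also be captured at oxygen to give hydrobenzofurans. An unstrained C–C bond must be broken next to a dienone and an allyl group. The final enolate is ambident at two oxygens, and alkylation at the C1 oxygen would give the transposed vinylogous ester.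
- Comparison: Alternative 1 is the better plan on step economy, on the C2=C3/allyl question and on forming C8 with C4. The two are equal in relying on a chiral catalyst to choose a face of a planar oxygenated π system and in carrying one sacrificial element (a C–C bond there, a formyl group here). The chosen plan is preferred because its catalyst class has been used with both reactant classes, because the C5-OMe/C1=O placement is built in, and because no skeletal C–C bond is cleaved.

Alternative 2: C4 is reached by desymmetrisation, through a temporary O–C5 bond from a hydroxyl on C7 that is later broken at C7–O. Forward, the prochiral 4-methoxydienone A4 would close reversibly by 5-exo-trig oxa-Michael addition of the C7 hydroxyl to C5 of one enone arm. This would give the cis-fused tetrahydrobenzofuranone A5 and fix C4. Afterwards the sequence would need benzylic C7–O hydrogenolysis, oxidation at C5, formation of the C5 methyl enol ether and allylation at C2.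
- In its favour: no chiral catalyst is needed for C4, since selection is thermodynamic within a rigid bicycle. The C4 methoxy group arrives directly if A4 is made by oxidative dearomatisation in methanol, which is a clear advantage over the chosen plan's methylation of a hindered tertiary alcohol. C2=C3 is never absent.
- Against: the C7 oxygen and stereocentre are made only to be destroyed. The position of the equilibrium between the two closures cannot be predicted with confidence. Hydrogenolysis must spare an enone, the late enol etherification of a C1/C5 dione is ambiguous, and the allyl group must be attached to an enone α-carbon.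
- Comparison: the two are equal in needing one externally controlled element. Alternative 2 is better on the C4–OMe bond and on C2=C3. It is worse on steps after the key step (about six operations against three) and on oxidation-state changes at C5 and C7.

Alternative 3: The cut is C4–C5. Forward, the acyclic keto-aldehyde A6 (C5 aldehyde, C4 ketone, C1 as a dioxolane) would meet a chiral triazolylidene carbene. The acyl-anion equivalent at C5 would add to the C4 ketone in a six-membered crossed-benzoin closure to give the α-ketol A7.
- In its favour: ring-forming aldehyde–ketone benzoin reactions that create tertiary carbinols are well established. The dioxolane keeps C1 and C5 distinct, which equals the chosen plan on the oxygen pattern. No hindered furan or sensitive enal is involved.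
- Against: C8 is α to the C4 ketone in A6 and is exposed to epimerisation under the basic conditions that generate the carbene. In the chosen plan C8 is at risk only in 5 at low temperature. The catalyst must still choose a ketone face next to C8, which is the same matched/mismatched question (equal). After A7 the route must still methylate a tertiary α-ketol, form the C5 enol ether, unmask C1, allylate C2 and dehydrogenate C2–C3, with the same regiochemical question as step 9.
- Comparison: the ring closure itself is equal or better in reliability. It sets only one bond and one stereocentre, needs a longer linear route to A6, and is the weakest on step economy.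

Key step: step 7

Assumption: the oxazaborolidinium catalyst is taken to show the same sense of induction toward an α-substituted acrolein with the furan as with simple dienes, so the catalyst from (R)-α,α-diphenylprolinol exposes the enal face (Re at the α-carbon) that leads to 13. If the sense is the opposite, the (S)-catalyst is used and nothing else changes.

Remark: names of 12–18 use the ring locants C1–C6 of the first section. The C4 descriptor is R in 12–15 and S in 16–18 for one and the same spatial arrangement, because C3 outranks C8 once C2=C3 exists.

## Route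

Step 1
Reactants: 1 (R)-4-benzyl-3-propanoyl-1,3-oxazolidin-2-one; 2 4-(bromomethyl)-1,2-dimethoxybenzene (3,4-dimethoxybenzyl bromide)
Product: 3 (R)-4-benzyl-3-[(S)-3-(3,4-dimethoxyphenyl)-2-methylpropanoyl]-1,3-oxazolidin-2-one
Conditions: NaN(SiMe3)2, THF, −78 °C; then 2, −78 → −20 °C
Reagents that add atoms: none
Why: Evans asymmetric alkylation; the chelated (Z)-sodium enolate is attacked by the reactive benzylic bromide on the face opposite the auxiliary benzyl group, which for the (R)-auxiliary sets C8 as S.

Step 2
Reactants: 3 (R)-4-benzyl-3-[(S)-3-(3,4-dimethoxyphenyl)-2-methylpropanoyl]-1,3-oxazolidin-2-one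
Product: 4 (S)-3-(3,4-dimethoxyphenyl)-2-methylpropan-1-ol
Conditions: LiBH4, H2O (1 equiv), Et2O, 0 °C
Reagents that add atoms: none
Why: Reductive cleavage of the N-acyl oxazolidinone; hydride attacks the exocyclic carbonyl and releases the primary alcohol without touching C8, and the auxiliary is recovered.

Step 3
Reactants: 4 (S)-3-(3,4-dimethoxyphenyl)-2-methylpropan-1-ol
Product: 5 (S)-3-(3,4-dimethoxyphenyl)-2-methylpropanal
Conditions: Dess–Martin periodinane, NaHCO3, CH2Cl2, 0 °C → rt; used at once
Reagents that add atoms: none
Why: Dess–Martin oxidation under bicarbonate buffering gives the α-branched aldehyde without enolisation, so the C8 configuration should be retained.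

Step 4
Reactants: 6 methyl (E)-3-methoxyacrylate; 5 (S)-3-(3,4-dimethoxyphenyl)-2-methylpropanal
Product: 8 5-[(S)-1-(3,4-dimethoxyphenyl)propan-2-yl]-4-methoxyfuran-2(5H)-one (both epimers at the lactone C5), via hydroxy ester adduct 7 (not isolated)
Conditions: LiN(i-Pr)2, THF, −95 °C; then 5, −95 → 0 °C; aq NH4Cl
Reagents that add atoms: none
Why: β-Lithiation of the methoxyacrylate (lithium held cis to the ester by chelation), 1,2-addition to the aldehyde and lactonisation of the cis-disposed alkoxide with loss of methoxide, the established route to 4-methoxybutenolides; the new carbinol centre need not be controlled because step 5 makes it sp2.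

Step 5
Reactants: 8 5-[(S)-1-(3,4-dimethoxyphenyl)propan-2-yl]-4-methoxyfuran-2(5H)-one
Product: 9 tert-butyl({5-[(S)-1-(3,4-dimethoxyphenyl)propan-2-yl]-4-methoxyfuran-2-yl}oxy)dimethylsilane
Conditions: t-BuMe2SiOTf, Et3N, CH2Cl2, 0 °C; filtration through basic alumina
Reagents that add atoms: tert-butyldimethylsilyl trifluoromethanesulfonate, CC(C)(C)[Si](C)(C)OS(=O)(=O)C(F)(F)F
Why: Soft enolisation; O-silylation of the lactone carbonyl acidifies the γ-hydrogen, which the amine removes to give the aromatic 2-silyloxyfuran, while C8 carries no acidic hydrogen and is untouched.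

Step 6
Reactants: 10 pent-4-enal
Product: 11 2-methylenepent-4-enal
Conditions: 37% aq HCHO, pyrrolidine (10 mol %), propanoic acid (10 mol %), i-PrOH, 45 °C; distilled and used fresh
Reagents that add atoms: formaldehyde, C=O
Why: Amine-catalysed Mannich condensation followed by elimination of the amine (α-methylenation of an aldehyde); the isolated terminal alkene is inert.

Step 7
Reactants: 9 tert-butyl({5-[(S)-1-(3,4-dimethoxyphenyl)propan-2-yl]-4-methoxyfuran-2-yl}oxy)dimethylsilane; 11 2-methylenepent-4-enal
Product: 13 (2S,4R)-2-allyl-2-formyl-4-hydroxy-5-methoxy-4-[(2S)-1-(3,4-dimethoxyphenyl)propan-2-yl]cyclohex-5-en-1-one, via bridged silyl ketal 12 (not isolated)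
Conditions: oxazaborolidinium bis(trifluoromethanesulfonyl)imide (20 mol %) made from (R)-α,α-diphenylprolinol, o-tolylboronic acid and HN(SO2CF3)2, CH2Cl2, −78 °C; then Et3N·3HF, THF, −78 → 0 °C
Reagents that add atoms: none
Why: The protonated oxazaborolidine binds the formyl oxygen of 11 (formyl C–H···O contact, one enal face covered by an aryl group), and furan 9 adds in a concerted but strongly asynchronous [4+2] cycloaddition in which C4 (pushed vinylogously by the silyloxy group and directly by the C5 methoxy group) bonds first to the unhindered CH2 terminus (C3) and C2 then closes on the silyloxocarbenium carbon C1. The closest known reaction type is the oxazaborolidinium-catalysed Diels–Alder reaction of 2-silyloxyfurans with α-substituted acroleins, followed by opening of the bridged silyl ketals to 4-hydroxycyclohexenones. The six-membered carbocycle C1–C6 closes in an intermolecular suprafacial [4+2] mode, the second bond C1–C2 being an enol-to-oxocarbenium closure, and gives 12. C4 is set by the furan face that is bonded, which is fixed by the catalyst-exposed enal face together with the exo-formyl/endo-allyl orientation usual for α-substituted acroleins, while C2 is set by the enal face alone and is erased in step 8. The step needs regioselectivity (secured by the furan polarisation and the unsubstituted enal terminus), exo selectivity, and reagent-controlled facial selectivity that overrides the small bias of C8, whose hydrogen lies toward the C5 methoxy group and leaves methyl on the wrong face and arylmethyl on the required one. The tert-butyldimethylsilyl group is kept because it migrates only slowly to the enolate oxygen, a migration that would release an open-chain Michael adduct that cannot be closed. Buffered fluoride then takes silicon from the bridgehead oxygen, the hemiketal collapses to the C1 ketone and the bridge oxygen stays on C4 as the tertiary hydroxyl, without a free alkoxide that could attack the formyl group or C1. Aromatisation is impossible because C2 and C4 are both fully substituted.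

Step 8
Reactants: 13 (2S,4R)-2-allyl-2-formyl-4-hydroxy-5-methoxy-4-[(2S)-1-(3,4-dimethoxyphenyl)propan-2-yl]cyclohex-5-en-1-one
Product: 14 (4R)-2-allyl-4-hydroxy-5-methoxy-4-[(2S)-1-(3,4-dimethoxyphenyl)propan-2-yl]cyclohex-5-en-1-one (both epimers at C2)
Conditions: K2CO3 (0.2 equiv), MeOH, 0 °C
Reagents that add atoms: none
Why: Retro-Claisen deformylation of a non-enolisable β-keto aldehyde; methoxide adds to the formyl group, the most electrophilic carbonyl, and the adduct expels the C1–C2 enolate, which is protonated to a C2 epimer mixture that step 9 flattens, while the vinylogous ester carbonyl C1 is too deactivated to compete.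

Step 9
Reactants: 14 (4R)-2-allyl-4-hydroxy-5-methoxy-4-[(2S)-1-(3,4-dimethoxyphenyl)propan-2-yl]cyclohex-5-en-1-one
Product: 17 (4S)-2-allyl-4-hydroxy-5-methoxy-4-[(2S)-1-(3,4-dimethoxyphenyl)propan-2-yl]cyclohexa-2,5-dien-1-one, via bis-silyl dienol ether 15 (not isolated), via silyl-protected dienone 16 (not isolated)
Conditions: LiN(i-Pr)2 (2.2 equiv), Me3SiCl, THF, −78 °C; then Pd(OAc)2 (1.1 equiv), MeCN, rt; then Et3N·3HF, THF, 0 °C
Reagents that add atoms: chlorotrimethylsilane, C[Si](C)(C)Cl (its silicon is carried only by 15 and 16 and is removed before 17)
Why: Saegusa–Ito oxidation; C2 is the only enolisable position, so a single silyl dienol ether forms (the tertiary alkoxide is silylated in passing), divalent palladium gives the C2 palladium enolate, and syn β-hydride elimination of a ring C3 hydrogen gives the dienone, which cannot aromatise because C4 is quaternary; fluoride then frees the C4 hydroxyl.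

Step 10
Reactants: 17 (4S)-2-allyl-4-hydroxy-5-methoxy-4-[(2S)-1-(3,4-dimethoxyphenyl)propan-2-yl]cyclohexa-2,5-dien-1-one
Product: 18 (4S)-2-allyl-4,5-dimethoxy-4-[(2S)-1-(3,4-dimethoxyphenyl)propan-2-yl]cyclohexa-2,5-dien-1-one
Conditions: NaH, MeI, THF, 0 °C → rt
Reagents that add atoms: iodomethane, CI
Why: Williamson ether synthesis on the sodium alkoxide of the tertiary quinol; no C–H of 17 is enolisable, so only oxygen is methylated, and C4 and C8 are not touched.

## Compound list

1 | (R)-4-benzyl-3-propanoyl-1,3-oxazolidin-2-one | CCC(=O)N1[C@H](Cc2ccccc2)COC1=O | starting material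
2 | 4-(bromomethyl)-1,2-dimethoxybenzene | COc1ccc(CBr)cc1OC | starting material
3 | (R)-4-benzyl-3-[(S)-3-(3,4-dimethoxyphenyl)-2-methylpropanoyl]-1,3-oxazolidin-2-one | O=C([C@@H](C)Cc1ccc(OC)c(OC)c1)N1[C@H](Cc2ccccc2)COC1=O | intermediate
4 | (S)-3-(3,4-dimethoxyphenyl)-2-methylpropan-1-ol | OC[C@@H](C)Cc1ccc(OC)c(OC)c1 | intermediate
5 | (S)-3-(3,4-dimethoxyphenyl)-2-methylpropanal | O=C[C@@H](C)Cc1ccc(OC)c(OC)c1 | intermediate
6 | methyl (E)-3-methoxyacrylate | CO/C=C/C(=O)OC | starting material
7 | methyl (2E,5S)-6-(3,4-dimethoxyphenyl)-4-hydroxy-3-methoxy-5-methylhex-2-enoate (C4 epimers; lithium alkoxide in the flask) | CO/C(C(O)[C@@H](C)Cc1ccc(OC)c(OC)c1)=C/C(=O)OC | intermediate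
8 | 5-[(S)-1-(3,4-dimethoxyphenyl)propan-2-yl]-4-methoxyfuran-2(5H)-one (epimers at lactone C5) | COC1=CC(=O)OC1[C@@H](C)Cc2ccc(OC)c(OC)c2 | intermediate
9 | tert-butyl({5-[(S)-1-(3,4-dimethoxyphenyl)propan-2-yl]-4-methoxyfuran-2-yl}oxy)dimethylsilane | COc1cc(O[Si](C)(C)C(C)(C)C)oc1[C@@H](C)Cc2ccc(OC)c(OC)c2 | intermediate
10 | pent-4-enal | C=CCCC=O | starting material
11 | 2-methylenepent-4-enal | C=CCC(=C)C=O | intermediate
12 | (1R,2S,4R)-2-allyl-1-[(tert-butyldimethylsilyl)oxy]-4-[(2S)-1-(3,4-dimethoxyphenyl)propan-2-yl]-5-methoxy-7-oxabicyclo[2.2.1]hept-5-ene-2-carbaldehyde (formyl exo, allyl endo) | C=CC[C@@]1(C=O)C[C@]2([C@@H](C)Cc3ccc(OC)c(OC)c3)O[C@@]1(O[Si](C)(C)C(C)(C)C)C=C2OC | intermediate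
13 | (2S,4R)-2-allyl-2-formyl-4-hydroxy-5-methoxy-4-[(2S)-1-(3,4-dimethoxyphenyl)propan-2-yl]cyclohex-5-en-1-one (formyl cis to hydroxyl) | C=CC[C@@]1(C=O)C[C@@](O)([C@@H](C)Cc2ccc(OC)c(OC)c2)C(OC)=CC1=O | intermediate
14 | (4R)-2-allyl-4-hydroxy-5-methoxy-4-[(2S)-1-(3,4-dimethoxyphenyl)propan-2-yl]cyclohex-5-en-1-one (C2 epimers) | C=CCC1C[C@@](O)([C@@H](C)Cc2ccc(OC)c(OC)c2)C(OC)=CC1=O | intermediate
15 | (4R)-2-allyl-5-methoxy-4-[(2S)-1-(3,4-dimethoxyphenyl)propan-2-yl]-1,4-bis(trimethylsilyloxy)cyclohexa-1,5-diene | C=CCC=1C[C@@](O[Si](C)(C)C)([C@@H](C)Cc2ccc(OC)c(OC)c2)C(OC)=CC=1O[Si](C)(C)C | intermediate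
16 | (4S)-2-allyl-5-methoxy-4-[(2S)-1-(3,4-dimethoxyphenyl)propan-2-yl]-4-(trimethylsilyloxy)cyclohexa-2,5-dien-1-one | C=CCC1=C[C@@](O[Si](C)(C)C)([C@@H](C)Cc2ccc(OC)c(OC)c2)C(OC)=CC1=O | intermediate
17 | (4S)-2-allyl-4-hydroxy-5-methoxy-4-[(2S)-1-(3,4-dimethoxyphenyl)propan-2-yl]cyclohexa-2,5-dien-1-one | C=CCC1=C[C@@](O)([C@@H](C)Cc2ccc(OC)c(OC)c2)C(OC)=CC1=O | intermediate
18 | (4S)-2-allyl-4,5-dimethoxy-4-[(2S)-1-(3,4-dimethoxyphenyl)propan-2-yl]cyclohexa-2,5-dien-1-one | C=CCC1=C[C@@](OC)([C@@H](C)Cc2ccc(OC)c(OC)c2)C(OC)=CC1=O | target

## Step count and least certain steps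

Total: 10 steps. Longest linear sequence: 9 steps (steps 1–5 and 7–10); step 6 is a one-step branch.

Step 7 (key step). The most likely failure is incomplete control of the furan face, since both the C8 bias and any leakage into the endo-formyl mode feed the C4 epimer. A second is silyl transfer to the enolate oxygen before the second bond forms, which would release an open-chain Michael adduct whose closure by an aldehyde enolate is thermodynamically uphill. A third is acid-induced desilylation of the electron-rich furan, or slow bonding at its fully substituted carbon. The fallback sets out from 9 and returns at 14, bypassing 13. A Mukaiyama–Michael addition of 9 to commercial 3-acryloyl-1,3-oxazolidin-2-one would be run with Cu(OTf)2 and 2,2'-(propane-2,2-diyl)bis(4-tert-butyl-4,5-dihydrooxazole), the ligand enantiomer being chosen for the C4 sense; C4 epimers are diastereomers and separable. This forms only the C3–C4 bond and gives the butenolide imide F1. LiN(SiMe3)2 would then close C1–C2 by Dieckmann-type attack of the imide enolate on the lactone carbonyl, a closure driven by deprotonation of the resulting β-keto imide F2. C-Allylation (allyl bromide, K2CO3, acetone) would give the quaternary β-keto imide F3. LiOH/H2O2 hydrolysis and decarboxylation of the β-keto acid on acidification would then deliver 14.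

Step 9. The most likely failure is β-hydride loss from the allylic side-chain methylene instead of ring C3. That would place the new double bond outside the ring and let a palladium hydride move the terminal alkene into conjugation. The fallback sets out from 14 and returns at 17 without a transition metal. The dianion of 14 (LiN(i-Pr)2, 2.2 equiv) would be selenenylated at C2 with PhSeBr to the α-phenylselanyl ketone F4. Oxidation (H2O2, pyridine, CH2Cl2, 0 °C) and concerted syn elimination of the selenoxide would give 17.

Step 4. The most likely failure is proton transfer from C8–H of 5 to the vinyllithium, which costs material and erodes C8, together with decomposition of the lithiated acrylate if the temperature rises. The fallback sets out from 5 and returns at 8. The much less basic lithium acetylide of methyl propiolate (LiN(i-Pr)2, THF, −78 °C) would add to 5 to give the hydroxy ynoate F5. Conjugate addition of methanol (NaOMe cat., MeOH) and lactonisation of the resulting methoxy enoate would give 8.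

Step 8. The most likely failure is transannular attack of the C4 alkoxide on C1 followed by expulsion of the C2 aldehyde enolate, a retro-Dieckmann opening back to a butenolide that competes with deformylation. Ring–chain tautomerism of the formyl group with the cis C4 hydroxyl may slow the desired attack. The fallback sets out from 13 and returns at 14 with no alkoxide formed. Pinnick oxidation (NaClO2, NaH2PO4, 2-methylbut-2-ene, t-BuOH/H2O) would give the β-keto acid F6, which would lose CO2 on gentle warming.

Step 10. The most likely failure is slow O-alkylation of the hindered tertiary alkoxide, leaving time for conjugate addition of the alkoxide to a second dienone or base-induced rearrangement of the quinol. The fallback changes the order of events: it sets out from 14 and returns at 18. The hydroxyl of 14 would be methylated without base-generated alkoxide (MeOTf, 2,6-di-tert-butyl-4-methylpyridine, CH2Cl2) to the methyl ether F7. F7 would then be taken through enol silylation to the silyl dienol ether F8 and oxidation with Pd(OAc)2 as in step 9, giving 18 directly.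

## Further compounds

F1 | step 7 | 3-{3-[(2R)-2-[(2S)-1-(3,4-dimethoxyphenyl)propan-2-yl]-3-methoxy-5-oxo-2,5-dihydrofuran-2-yl]propanoyl}-1,3-oxazolidin-2-one | O=C(CC[C@@]1(OC(=O)C=C1OC)[C@@H](C)Cc2ccc(OC)c(OC)c2)N3CCOC3=O
F2 | step 7 | (4R)-4-hydroxy-5-methoxy-4-[(2S)-1-(3,4-dimethoxyphenyl)propan-2-yl]-2-(2-oxo-1,3-oxazolidine-3-carbonyl)cyclohex-5-en-1-one (C2 epimers) | O=C(C1C[C@@](O)([C@@H](C)Cc2ccc(OC)c(OC)c2)C(OC)=CC1=O)N3CCOC3=O
F3 | step 7 | (4R)-2-allyl-4-hydroxy-5-methoxy-4-[(2S)-1-(3,4-dimethoxyphenyl)propan-2-yl]-2-(2-oxo-1,3-oxazolidine-3-carbonyl)cyclohex-5-en-1-one (C2 epimers) | C=CCC1(C(=O)N2CCOC2=O)C[C@@](O)([C@@H](C)Cc3ccc(OC)c(OC)c3)C(OC)=CC1=O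
F4 | step 9 | (4R)-2-allyl-4-hydroxy-5-methoxy-4-[(2S)-1-(3,4-dimethoxyphenyl)propan-2-yl]-2-(phenylselanyl)cyclohex-5-en-1-one (C2 epimers) | C=CCC1([Se]c2ccccc2)C[C@@](O)([C@@H](C)Cc3ccc(OC)c(OC)c3)C(OC)=CC1=O
F5 | step 4 | methyl (5S)-6-(3,4-dimethoxyphenyl)-4-hydroxy-5-methylhex-2-ynoate (C4 epimers) | COC(=O)C#CC(O)[C@@H](C)Cc1ccc(OC)c(OC)c1
F6 | step 8 | (2R,4R)-2-allyl-4-hydroxy-5-methoxy-4-[(2S)-1-(3,4-dimethoxyphenyl)propan-2-yl]-1-oxocyclohex-5-ene-2-carboxylic acid | C=CC[C@@]1(C(=O)O)C[C@@](O)([C@@H](C)Cc2ccc(OC)c(OC)c2)C(OC)=CC1=O
F7 | step 10 | (4R)-2-allyl-4,5-dimethoxy-4-[(2S)-1-(3,4-dimethoxyphenyl)propan-2-yl]cyclohex-5-en-1-one (C2 epimers) | C=CCC1C[C@@](OC)([C@@H](C)Cc2ccc(OC)c(OC)c2)C(OC)=CC1=O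
F8 | step 10 | (4R)-2-allyl-4,5-dimethoxy-4-[(2S)-1-(3,4-dimethoxyphenyl)propan-2-yl]-1-(trimethylsilyloxy)cyclohexa-1,5-diene | C=CCC=1C[C@@](OC)([C@@H](C)Cc2ccc(OC)c(OC)c2)C(OC)=CC=1O[Si](C)(C)C
A1 | alternative 1 | 2-allyl-4,4,5-trimethoxycyclohexa-2,5-dien-1-one | C=CCC1=CC(OC)(OC)C(OC)=CC1=O
A2 | alternative 1 | (Z)-1,2-dimethoxy-4-(prop-1-en-1-yl)benzene | C/C=C\c1ccc(OC)c(OC)c1
A3 | alternative 1 | 3-allyl-7-endo-(3,4-dimethoxyphenyl)-5-methoxy-6-endo-methylbicyclo[3.2.1]oct-3-ene-2,8-dione | C=CCC1=C[C@@]2(OC)[C@@H](C)[C@@H](c3ccc(OC)c(OC)c3)[C@H](C2=O)C1=O
A4 | alternative 2 | 4-[1-(3,4-dimethoxyphenyl)-1-hydroxypropan-2-yl]-4-methoxycyclohexa-2,5-dien-1-one (C7 and C8 defined, ring C4 prochiral) | O=C1C=CC(OC)(C=C1)[C@@H](C)[C@H](c1ccc(OC)c(OC)c1)O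
A5 | alternative 2 | cis-fused 2-(3,4-dimethoxyphenyl)-3a-methoxy-3-methyl-2,3,3a,7a-tetrahydrobenzofuran-6(7H)-one | O=C1C=C[C@@]2(OC)[C@@H](C)[C@H](c3ccc(OC)c(OC)c3)O[C@H]2C1
A6 | alternative 3 | 2-{2-[5-(3,4-dimethoxyphenyl)-4-methyl-3-oxopentyl]-1,3-dioxolan-2-yl}acetaldehyde (C8 defined) | O=CCC1(OCCO1)CCC(=O)[C@@H](C)Cc1ccc(OC)c(OC)c1
A7 | alternative 3 | 8-hydroxy-8-[1-(3,4-dimethoxyphenyl)propan-2-yl]-1,4-dioxaspiro[4.5]decan-7-one | C1C[C@@](O)([C@@H](C)Cc2ccc(OC)c(OC)c2)C(=O)CC13OCCO3
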